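**Plan**

- Retrosynthesis: the acetyl group is cut from C5 first (C5–C bond, back to a pyrrol-2-yl triflate, i.e. a lactam C5=O). Then the pyrrole ring is cut at N1–C5 and C2–C3.
- Enabling feature: C3=C4 carries two identical indol-3-yl groups and, together with C5, maps onto a symmetric 2,3-diarylcyclopropenone. N1 and C2 with its carboxyl map onto the C=N bond of an N-sulfonyl iminoacetate.
- The cyclopropenone is cut at its two aryl–ring bonds (twofold Friedel–Crafts arylation of a C3Cl3 unit by N-tosylindole).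
- Forward: tosylindole, then the cyclopropenone; separately the imine; a phosphine-catalysed three- to five-membered ring expansion closes the only new ring (the pyrrolinone). Triflation with aromatisation, Stille coupling with hydrolysis, and global deprotection finish the route.
- Stereochemistry: the target is achiral. The one stereocentre formed (C2, in the ring expansion) is racemic and becomes sp2 on aromatisation in step 5.

Key step: step 4

Remarks: Ts = p-toluenesulfonyl. The ethyl ester is carried because ethyl glyoxylate is the standard commercial glyoxylate; it is cleaved in the last step. Phosphine- and palladium-bound species of the catalytic cycles are described in the Why lines and are not numbered.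

**Route**

Step 1
Reactants: 1 indole
Product: 2 1-tosyl-1H-indole
Conditions: TsCl, 50% aq NaOH, Bu4NHSO4 (cat.), CH2Cl2, 0 °C to rt
Reagents that add atoms: p-toluenesulfonyl chloride (TsCl), Cc1ccc(S(=O)(=O)Cl)cc1
Why: N-sulfonylation of the indole anion under phase-transfer conditions; the tosyl group masks N–H and damps the ring so that the later Friedel–Crafts arylation should stop at one substitution per indole, at C3.

Step 2
Reactants: 2 1-tosyl-1H-indole (2 equiv); 3 tetrachlorocyclopropene
Product: 6 2,3-bis(1-tosyl-1H-indol-3-yl)cycloprop-2-en-1-one, via trichlorocyclopropenium tetrachloroaluminate 4 (not isolated), via chlorobis(1-tosylindol-3-yl)cyclopropenium tetrachloroaluminate 5 (not isolated)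
Conditions: AlCl3 (1.1 equiv), CH2Cl2, rt; then 2, −78 °C to rt; then ice/H2O
Reagents that add atoms: water, O
Why: twofold Friedel–Crafts arylation of the aromatic trichlorocyclopropenium cation 4 by C3 of the N-sulfonylindole (the position at which such indoles are acylated under AlCl3), then hydrolysis of salt 5 on aqueous quench; two equivalents of indole and low temperature are meant to stop the sequence before a third arylation.

Step 3
Reactants: 7 ethyl glyoxylate; 8 p-toluenesulfonyl isocyanate
Product: 9 ethyl (E)-2-(tosylimino)acetate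
Conditions: toluene, reflux; concentrated and used crude
Reagents that add atoms: none
Why: condensation of the aldehyde with the sulfonyl isocyanate with extrusion of CO2 (aza-Wittig-type exchange of C=O for C=N), the standard entry to N-sulfonyl iminoacetates; the E imine is moisture-sensitive and is therefore used directly.

Step 4
Reactants: 6 2,3-bis(1-tosyl-1H-indol-3-yl)cycloprop-2-en-1-one; 9 ethyl (E)-2-(tosylimino)acetate (1.5 equiv, added slowly)
Product: 10 ethyl 5-oxo-1-tosyl-3,4-bis(1-tosyl-1H-indol-3-yl)-2,5-dihydro-1H-pyrrole-2-carboxylate (racemic)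
Conditions: PMe3 (20 mol%), CH2Cl2, 4 Å MS, 0 °C to rt
Reagents that add atoms: none
Why: The phosphine adds in conjugate fashion to the strained enone of 6 and the three-membered ring opens to an α-ketenyl phosphonium ylide, the same species whichever of the two equivalent ring bonds to the carbonyl breaks, because 6 is symmetric. The ylide carbon adds Mannich-fashion to the electron-poor imine carbon of 9 (C2–C3), the sulfonamide anion closes onto the sp carbon of the ketene (N1–C5, 5-exo-dig, the C=O staying outside the ring), and the phosphonium enolate expels PMe3 by β-elimination, restoring C3=C4 and turning the catalyst over. The closest known reaction type is the phosphine-catalysed formal [3+2] ring expansion of diarylcyclopropenones with aldehydes, ketoesters and N-sulfonyl imines to butenolides and unsaturated γ-lactams, applied here to a bis(heteroaryl)cyclopropenone. The one new stereocentre, C2, forms without control as a racemate, which is of no consequence because it is erased in step 5. The selectivity needed is C–C bond formation at the imine carbon in place of attack at nitrogen or Wittig-type olefination; the polarity of the sulfonyl iminoacetate and the fast intramolecular capture of the ketene should secure it, while the N-tosyl groups keep the indole rings from reacting with 9.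

Step 5
Reactants: 10 ethyl 5-oxo-1-tosyl-3,4-bis(1-tosyl-1H-indol-3-yl)-2,5-dihydro-1H-pyrrole-2-carboxylate
Product: 12 ethyl 1-tosyl-3,4-bis(1-tosyl-1H-indol-3-yl)-5-(trifluoromethylsulfonyloxy)-1H-pyrrole-2-carboxylate, via potassium pyrrol-2-olate 11 (not isolated)
Conditions: KN(SiMe3)2, THF, −78 °C; then PhNTf2, −78 to 0 °C
Reagents that add atoms: N-phenylbis(trifluoromethanesulfonimide) (PhNTf2), O=S(=O)(N(c1ccccc1)S(=O)(=O)C(F)(F)F)C(F)(F)F
Why: the C2–H is flanked by the ester, the sulfonamide nitrogen and the enone, so the amide base should remove it to give the aromatic pyrrol-2-olate 11, which is sulfonylated on oxygen (enolate O-triflation); any double-bond tautomer of 10 converges on the same anion.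

Step 6
Reactants: 12 ethyl 1-tosyl-3,4-bis(1-tosyl-1H-indol-3-yl)-5-(trifluoromethylsulfonyloxy)-1H-pyrrole-2-carboxylate
Product: 14 ethyl 5-acetyl-1-tosyl-3,4-bis(1-tosyl-1H-indol-3-yl)-1H-pyrrole-2-carboxylate, via 1-ethoxyvinyl enol ether 13 (not isolated)
Conditions: tributyl(1-ethoxyvinyl)stannane, Pd(PPh3)4 (10 mol%), LiCl (3 equiv), CuI (20 mol%), DMF, 80 °C; then 1 M HCl, THF, rt
Reagents that add atoms: tributyl(1-ethoxyvinyl)stannane, CCCC[Sn](CCCC)(CCCC)C(=C)OCC; water, O
Why: Stille coupling of the electron-poor heteroaryl triflate (oxidative addition to zerovalent palladium, chloride to open the triflate-derived complex, CuI to speed tin-to-palladium transfer at the hindered position) installs the masked acetyl group as enol ether 13, which dilute acid hydrolyses to the methyl ketone.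

Step 7
Reactants: 14 ethyl 5-acetyl-1-tosyl-3,4-bis(1-tosyl-1H-indol-3-yl)-1H-pyrrole-2-carboxylate
Product: 15 5-acetyl-3,4-di(1H-indol-3-yl)-1H-pyrrole-2-carboxylic acid
Conditions: KOH (excess), THF/EtOH/H2O, 70 °C; then 1 M HCl to pH 3, 0 °C
Reagents that add atoms: potassium hydroxide, [K+].[OH-]
Why: hydroxide should cleave the three N-sulfonyl groups (the doubly acyl-flanked pyrrole one first, the indole ones on heating) and saponify the ethyl ester in one operation; cold acidification liberates the acid, which the 5-acetyl group stabilises against decarboxylation.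

**Compound list**

1 | indole | c1ccc2[nH]ccc2c1 | starting material
2 | 1-tosyl-1H-indole | Cc1ccc(S(=O)(=O)n2ccc3ccccc32)cc1 | intermediate
3 | tetrachlorocyclopropene | ClC1=C(Cl)C1(Cl)Cl | starting material
4 | trichlorocyclopropenium tetrachloroaluminate | Cl[C+]1C(Cl)=C1Cl.Cl[Al-](Cl)(Cl)Cl | intermediate
5 | chlorobis(1-tosylindol-3-yl)cyclopropenium tetrachloroaluminate | Cl[C+]1C(c2cn(S(=O)(=O)c3ccc(C)cc3)c3ccccc23)=C1c1cn(S(=O)(=O)c2ccc(C)cc2)c2ccccc12.Cl[Al-](Cl)(Cl)Cl | intermediate
6 | 2,3-bis(1-tosyl-1H-indol-3-yl)cycloprop-2-en-1-one | O=C1C(c2cn(S(=O)(=O)c3ccc(C)cc3)c3ccccc23)=C1c1cn(S(=O)(=O)c2ccc(C)cc2)c2ccccc12 | intermediate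
7 | ethyl glyoxylate | CCOC(=O)C=O | starting material
8 | p-toluenesulfonyl isocyanate | Cc1ccc(S(=O)(=O)N=C=O)cc1 | starting material
9 | ethyl (E)-2-(tosylimino)acetate | CCOC(=O)/C=N/S(=O)(=O)c1ccc(C)cc1 | intermediate
10 | ethyl 5-oxo-1-tosyl-3,4-bis(1-tosyl-1H-indol-3-yl)-2,5-dihydro-1H-pyrrole-2-carboxylate (racemic) | CCOC(=O)C1N(S(=O)(=O)c2ccc(C)cc2)C(=O)C(c2cn(S(=O)(=O)c3ccc(C)cc3)c3ccccc23)=C1c1cn(S(=O)(=O)c2ccc(C)cc2)c2ccccc12 | intermediate
11 | potassium 5-(ethoxycarbonyl)-1-tosyl-3,4-bis(1-tosyl-1H-indol-3-yl)-1H-pyrrol-2-olate | CCOC(=O)c1c(-c2cn(S(=O)(=O)c3ccc(C)cc3)c3ccccc23)c(-c2cn(S(=O)(=O)c3ccc(C)cc3)c3ccccc23)c([O-])n1S(=O)(=O)c1ccc(C)cc1.[K+] | intermediate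
12 | ethyl 1-tosyl-3,4-bis(1-tosyl-1H-indol-3-yl)-5-(trifluoromethylsulfonyloxy)-1H-pyrrole-2-carboxylate | CCOC(=O)c1c(-c2cn(S(=O)(=O)c3ccc(C)cc3)c3ccccc23)c(-c2cn(S(=O)(=O)c3ccc(C)cc3)c3ccccc23)c(OS(=O)(=O)C(F)(F)F)n1S(=O)(=O)c1ccc(C)cc1 | intermediate
13 | ethyl 5-(1-ethoxyvinyl)-1-tosyl-3,4-bis(1-tosyl-1H-indol-3-yl)-1H-pyrrole-2-carboxylate | CCOC(=C)c1c(-c2cn(S(=O)(=O)c3ccc(C)cc3)c3ccccc23)c(-c2cn(S(=O)(=O)c3ccc(C)cc3)c3ccccc23)c(C(=O)OCC)n1S(=O)(=O)c1ccc(C)cc1 | intermediate
14 | ethyl 5-acetyl-1-tosyl-3,4-bis(1-tosyl-1H-indol-3-yl)-1H-pyrrole-2-carboxylate | CCOC(=O)c1c(-c2cn(S(=O)(=O)c3ccc(C)cc3)c3ccccc23)c(-c2cn(S(=O)(=O)c3ccc(C)cc3)c3ccccc23)c(C(C)=O)n1S(=O)(=O)c1ccc(C)cc1 | intermediate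
15 | 5-acetyl-3,4-di(1H-indol-3-yl)-1H-pyrrole-2-carboxylic acid | CC(=O)c1[nH]c(C(=O)O)c(-c2c[nH]c3ccccc23)c1-c1c[nH]c2ccccc12 | target

**Step count**

Total: 7 steps. Longest linear sequence: 6 steps (steps 1, 2, 4, 5, 6 and 7 from indole); step 3 is a one-step branch.

**Steps most likely to fail**

Step 4. The electrophilic imine may be consumed unproductively by the phosphine, or the hindered bis(indolyl) ylide may add so slowly that olefination or ketene oligomerisation outruns ring closure. The fallback builds the pyrrole by twofold Suzuki–Miyaura coupling; it sets out from 2 and rejoins the route at 14, so that steps 5 and 6 are not needed. Bromination of 2 at C3 (Br2, CH2Cl2, 0 °C) would give 3-bromo-1-tosyl-1H-indole F1. Miyaura borylation (bis(pinacolato)diboron, Pd(dppf)Cl2, KOAc, dioxane, 90 °C) would give 1-tosyl-3-(4,4,5,5-tetramethyl-1,3,2-dioxaborolan-2-yl)-1H-indole F2. Commercial ethyl 5-acetyl-1H-pyrrole-2-carboxylate would be brominated at both free ring positions (NBS, DMF) to ethyl 5-acetyl-3,4-dibromo-1H-pyrrole-2-carboxylate F3 and N-tosylated (NaH, TsCl, THF) to ethyl 5-acetyl-3,4-dibromo-1-tosyl-1H-pyrrole-2-carboxylate F4. Coupling of F4 with F2 (2.5 equiv; Pd(PPh3)4, K3PO4, dioxane with a little water, 80 °C) should give 14.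

Step 2. The second arylation of the aryl-stabilised cyclopropenium ion by the deactivated sulfonylindole may stall, or the sequence may run on to a third arylation. The fallback makes the cyclopropenone from the diarylalkyne and difluorocarbene; it sets out from 1 and rejoins at 6. Iodination of 1 (I2, KOH, DMF) would give 3-iodo-1H-indole F5, tosylated in the same flask (NaH, TsCl) to 3-iodo-1-tosyl-1H-indole F6. Sonogashira coupling with trimethylsilylacetylene (Pd(PPh3)2Cl2, CuI, Et3N, THF) would give 1-tosyl-3-[(trimethylsilyl)ethynyl]-1H-indole F7, and desilylation (K2CO3, MeOH, rt) 3-ethynyl-1-tosyl-1H-indole F8. A second Sonogashira coupling of F8 with F6 would give 1,2-bis(1-tosyl-1H-indol-3-yl)ethyne F9. Difluorocarbene addition (TMSCF3, NaI, THF, 65 °C) would give 3,3-difluoro-1,2-bis(1-tosyl-1H-indol-3-yl)cyclopropene F10, which hydrolyses on wet silica gel to 6.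

Step 6. Tin-to-palladium transfer at the tetrasubstituted triflate, flanked by the N-tosyl group and an indolyl ring, may be slow, so that protodestannylation and S–O cleavage back to the lactam win. The fallback dispenses with transmetalation; it sets out from 12 and rejoins at 14. A Heck reaction of 12 with butyl vinyl ether under cationic conditions (Pd(OAc)2, 1,3-bis(diphenylphosphino)propane, Et3N, DMF, 80 °C) should arylate the oxygen-bearing carbon of the olefin and give ethyl 5-(1-butoxyvinyl)-1-tosyl-3,4-bis(1-tosyl-1H-indol-3-yl)-1H-pyrrole-2-carboxylate F11. Hydrolysis with 1 M HCl in THF then gives 14.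

**Further compounds**

F1 | step 4 | 3-bromo-1-tosyl-1H-indole | Cc1ccc(S(=O)(=O)n2cc(Br)c3ccccc32)cc1
F2 | step 4 | 1-tosyl-3-(4,4,5,5-tetramethyl-1,3,2-dioxaborolan-2-yl)-1H-indole | Cc1ccc(S(=O)(=O)n2cc(B3OC(C)(C)C(C)(C)O3)c3ccccc32)cc1
F3 | step 4 | ethyl 5-acetyl-3,4-dibromo-1H-pyrrole-2-carboxylate | CCOC(=O)c1[nH]c(C(C)=O)c(Br)c1Br
F4 | step 4 | ethyl 5-acetyl-3,4-dibromo-1-tosyl-1H-pyrrole-2-carboxylate | CCOC(=O)c1c(Br)c(Br)c(C(C)=O)n1S(=O)(=O)c1ccc(C)cc1
F5 | step 2 | 3-iodo-1H-indole | Ic1c[nH]c2ccccc12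
F6 | step 2 | 3-iodo-1-tosyl-1H-indole | Cc1ccc(S(=O)(=O)n2cc(I)c3ccccc32)cc1
F7 | step 2 | 1-tosyl-3-[(trimethylsilyl)ethynyl]-1H-indole | Cc1ccc(S(=O)(=O)n2cc(C#C[Si](C)(C)C)c3ccccc32)cc1
F8 | step 2 | 3-ethynyl-1-tosyl-1H-indole | Cc1ccc(S(=O)(=O)n2cc(C#C)c3ccccc32)cc1
F9 | step 2 | 1,2-bis(1-tosyl-1H-indol-3-yl)ethyne | Cc1ccc(S(=O)(=O)n2cc(C#Cc3cn(S(=O)(=O)c4ccc(C)cc4)c4ccccc34)c3ccccc32)cc1
F10 | step 2 | 3,3-difluoro-1,2-bis(1-tosyl-1H-indol-3-yl)cyclopropene | FC1(F)C(c2cn(S(=O)(=O)c3ccc(C)cc3)c3ccccc23)=C1c1cn(S(=O)(=O)c2ccc(C)cc2)c2ccccc12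
F11 | step 6 | ethyl 5-(1-butoxyvinyl)-1-tosyl-3,4-bis(1-tosyl-1H-indol-3-yl)-1H-pyrrole-2-carboxylate | CCCCOC(=C)c1c(-c2cn(S(=O)(=O)c3ccc(C)cc3)c3ccccc23)c(-c2cn(S(=O)(=O)c3ccc(C)cc3)c3ccccc23)c(C(=O)OCC)n1S(=O)(=O)c1ccc(C)cc1
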